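**Retrosynthetic overview**
1. The (R)-lactol comes from neutral hydrogenolysis of its resolved, configurationally stable O-benzyl acetal; the ring A CH2OH comes from a CHO group by borohydride reduction.
2. The seven-membered depsidone lactone (the last ring formed) comes from carbodiimide lactonisation of a diaryl-ether hydroxy acid.
3. The diaryl ether comes from SNAr of a ring B phenol on a ring A 2-fluoro-3-formylbenzoate, itself made from 3-fluoro-5-methylanisole.
4. Ring B comes from a 3-alkoxyphthalide built de novo: intermolecular Michael addition of methyl 3-oxopentanoate to methyl (E)-4,4-dimethoxybut-2-enoate (key C–C bond), Dieckmann closure and dehydrogenation; the fifth oxygen is added by bromination, borylation and oxidation.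
5. Ring order: ring B carbocycle, then its γ-lactone acetal ring, then (ring A bought as an arene) the depsidone ring.

Assumption: the lactol carbon is the only stereocentre and can epimerise by ring-chain tautomerism, so it is carried and resolved as its stable O-benzyl acetal, unveiled last under neutral conditions, and the product is kept cold in aprotic, base-free media.

**Route**

Step 1
Reactants: 1 trimethyl phosphonoacetate; 2 2,2-dimethoxyacetaldehyde (60 wt% in water)
Product: 3 methyl (E)-4,4-dimethoxybut-2-enoate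
Conditions: K2CO3 (1.5 equiv), H2O/THF, 0 °C to rt
Reagents that add atoms: none
Why: Horner–Wadsworth–Emmons olefination of a non-enolisable aldehyde with a stabilised phosphonate gives the E-enoate; no stereocentre is formed.

Step 2
Reactants: 3 methyl (E)-4,4-dimethoxybut-2-enoate; 4 methyl 3-oxopentanoate
Product: 6 methyl 6-(dimethoxymethyl)-3-methyl-2,4-dioxocyclohexane-1-carboxylate (diastereomer mixture), via Michael adduct 5 (not isolated)
Conditions: NaOMe (1.2 equiv), MeOH, 0 °C, add 4 then 3, reflux 8 h; AcOH to pH 5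
Reagents that add atoms: none
Why: Intermolecular Michael addition of the keto ester enolate to the enoate joins the two fragments (the later C3a–C7a bond of ring B), and Dieckmann (intramolecular Claisen) closure is driven by the stabilised β-diketone enolate; the unselective stereocentres are erased on aromatisation.

Step 3
Reactants: 6 methyl 6-(dimethoxymethyl)-3-methyl-2,4-dioxocyclohexane-1-carboxylate
Product: 7 methyl 6-(dimethoxymethyl)-2,4-dihydroxy-3-methylbenzoate
Conditions: DDQ (1.1 equiv), 1,4-dioxane, rt to 60 °C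
Reagents that add atoms: none
Why: Dehydrogenative aromatisation of the enolised cyclohexane-1,3-dione by hydride abstraction with the quinone is neutral enough to spare the acetal, and every dehydro tautomer drains to the resorcylate.

Step 4
Reactants: 7 methyl 6-(dimethoxymethyl)-2,4-dihydroxy-3-methylbenzoate
Product: 9 racemic lactol 3,5,7-trihydroxy-6-methyl-3H-isobenzofuran-1-one, via aldehyde ester 8 (not isolated)
Conditions: 1 M HCl/THF, rt; then aqueous NaOH to pH 13, rt, N2; then HCl to pH 2
Reagents that add atoms: water, O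
Why: Acetal hydrolysis is followed by neighbouring-group-assisted cleavage of the hindered methyl ester (hydroxide adds to the formyl group and the alkoxide attacks the ester), and acidification closes the 2-formylbenzoic acid to its ring tautomer, the lactol centre forming as a racemate.

Step 5
Reactants: 9 racemic lactol 3,5,7-trihydroxy-6-methyl-3H-isobenzofuran-1-one
Product: 10 racemic 3-(benzyloxy)-5,7-dihydroxy-6-methyl-3H-isobenzofuran-1-one
Conditions: BnOH (5 equiv), camphorsulfonic acid (10 mol%), toluene, 50 °C, 4 Å molecular sieves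
Reagents that add atoms: benzyl alcohol, OCc1ccccc1
Why: Fischer-type pseudo-esterification (acid-catalysed acetalisation through the benzylic oxocarbenium ion) converts the labile lactol into a configurationally stable O-benzyl acetal, formed racemic.

Step 6
Reactants: 10 racemic 3-(benzyloxy)-5,7-dihydroxy-6-methyl-3H-isobenzofuran-1-one
Product: 11 racemic 3-(benzyloxy)-5,7-bis(methoxymethoxy)-6-methyl-3H-isobenzofuran-1-one
Conditions: NaH (2.5 equiv), MOMCl (2.6 equiv), DMF, 0 °C to rt
Reagents that add atoms: chloromethyl methyl ether, COCCl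
Why: Williamson-type O-alkylation of both sodium phenoxides (including the chelated C7 hydroxyl) installs acid-labile ethers that survive base, palladium and peroxide.

Step 7
Reactants: 11 racemic 3-(benzyloxy)-5,7-bis(methoxymethoxy)-6-methyl-3H-isobenzofuran-1-one
Product: 12 racemic 3-(benzyloxy)-4-bromo-5,7-bis(methoxymethoxy)-6-methyl-3H-isobenzofuran-1-one
Conditions: NBS (1.05 equiv), MeCN, 0 °C to rt, dark
Reagents that add atoms: N-bromosuccinimide, O=C1CCC(=O)N1Br
Why: Electrophilic aromatic bromination can only occur at C4, the single free ring position, which is ortho and para to the two alkoxy groups.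

Step 8
Reactants: 12 racemic 3-(benzyloxy)-4-bromo-5,7-bis(methoxymethoxy)-6-methyl-3H-isobenzofuran-1-one
Product: 14 racemic phenol 3-(benzyloxy)-4-hydroxy-5,7-bis(methoxymethoxy)-6-methyl-3H-isobenzofuran-1-one, via pinacol boronate 13 (not isolated)
Conditions: B2pin2 (1.5 equiv), Pd(OAc)2 (5 mol%), SPhos (10 mol%), KOAc (3 equiv), 1,4-dioxane, 90 °C; then THF, 30% H2O2, aqueous NaHCO3, 0 °C to rt
Reagents that add atoms: bis(pinacolato)diboron, CC1(C)OB(OC1(C)C)B1OC(C)(C)C(C)(C)O1 (boron of 13 only); hydrogen peroxide, OO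
Why: Miyaura borylation with a bulky biarylphosphine suits di-ortho-substituted aryl bromides, and peroxide-induced 1,2-aryl shift from boron to oxygen gives the phenol while both other ring oxygens stay protected.

Step 9
Reactants: 15 1-fluoro-3-methoxy-5-methylbenzene
Product: 16 2-bromo-1-fluoro-5-methoxy-3-methylbenzene
Conditions: NBS (1.0 equiv), MeCN, 0 °C to rt
Reagents that add atoms: N-bromosuccinimide, O=C1CCC(=O)N1Br
Why: Electrophilic aromatic bromination of an anisole with NBS in acetonitrile goes para to the methoxy group, placing bromine between F and CH3.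

Step 10
Reactants: 16 2-bromo-1-fluoro-5-methoxy-3-methylbenzene
Product: 18 3-bromo-2-fluoro-6-methoxy-4-methylbenzaldehyde, via aryllithium 17 (not isolated)
Conditions: LiN(iPr)2 (1.1 equiv), THF, −78 °C, 1 h; DMF (1.5 equiv), −78 to 0 °C; aqueous HCl
Reagents that add atoms: N,N-dimethylformamide, CN(C)C=O
Why: Directed ortho-metalation by the amide base removes the most acidic proton (between F and OMe) without touching the bromide, and formylation of the aryllithium with DMF follows.

Step 11
Reactants: 18 3-bromo-2-fluoro-6-methoxy-4-methylbenzaldehyde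
Product: 19 2-(3-bromo-2-fluoro-6-methoxy-4-methylphenyl)-1,3-dioxolane
Conditions: ethylene glycol (3 equiv), TsOH·H2O (2 mol%), toluene, reflux, Dean–Stark
Reagents that add atoms: ethylene glycol, OCCO
Why: Acid-catalysed acetalisation with water removal masks the aldehyde against the organolithium of the next step.

Step 12
Reactants: 19 2-(3-bromo-2-fluoro-6-methoxy-4-methylphenyl)-1,3-dioxolane
Product: 21 allyl 3-(1,3-dioxolan-2-yl)-2-fluoro-4-methoxy-6-methylbenzoate, via aryllithium 20 (not isolated)
Conditions: n-BuLi (1.05 equiv), THF, −78 °C, 15 min; cannulation into allyl chloroformate (2 equiv), THF, −78 °C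
Reagents that add atoms: allyl chloroformate, C=CCOC(=O)Cl
Why: Bromine–lithium exchange is fast and regiochemically unambiguous, the ortho-fluoro aryllithium does not lose LiF at −78 °C, and inverse-addition acylation with the chloroformate stops at the hindered ester.

Step 13
Reactants: 21 allyl 3-(1,3-dioxolan-2-yl)-2-fluoro-4-methoxy-6-methylbenzoate
Product: 22 allyl 2-fluoro-3-formyl-4-methoxy-6-methylbenzoate
Conditions: 1 M HCl, THF, rt
Reagents that add atoms: water, O
Why: Mild acetal hydrolysis frees the aldehyde, leaving a fluoride flanked by formyl and ester groups and thus activated for SNAr.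

Step 14
Reactants: 14 racemic phenol 3-(benzyloxy)-4-hydroxy-5,7-bis(methoxymethoxy)-6-methyl-3H-isobenzofuran-1-one; 22 allyl 2-fluoro-3-formyl-4-methoxy-6-methylbenzoate
Product: 23 racemic allyl 2-{[3-(benzyloxy)-5,7-bis(methoxymethoxy)-6-methyl-1-oxo-1,3-dihydroisobenzofuran-4-yl]oxy}-3-formyl-4-methoxy-6-methylbenzoate
Conditions: K2CO3 (2 equiv), DMF, 60 °C, N2
Reagents that add atoms: none
Why: Nucleophilic aromatic substitution (addition–elimination) pairs an electron-rich phenoxide with a fluoride activated by an ortho formyl and an ortho ester group, the electronically matched way to make this tetra-ortho-substituted diaryl ether.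

Step 15
Reactants: 23 racemic allyl ester diaryl ether
Product: 24 racemic 2-{[3-(benzyloxy)-5,7-bis(methoxymethoxy)-6-methyl-1-oxo-1,3-dihydroisobenzofuran-4-yl]oxy}-3-formyl-4-methoxy-6-methylbenzoic acid
Conditions: Pd(PPh3)4 (5 mol%), N-methylaniline (3 equiv), THF, rt
Reagents that add atoms: none
Why: Tsuji–Trost deallylation, in which zerovalent palladium ionises the allyl ester to a π-allyl complex trapped by the weakly basic amine, frees the hindered acid without touching the aldehyde, acetal or lactone, and no free ortho phenol is yet present for a Smiles rearrangement.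

Step 16
Reactants: 24 racemic bis-MOM acid
Product: 25 racemic 2-{[3-(benzyloxy)-5,7-dihydroxy-6-methyl-1-oxo-1,3-dihydroisobenzofuran-4-yl]oxy}-3-formyl-4-methoxy-6-methylbenzoic acid
Conditions: TsOH·H2O (0.3 equiv), BnOH (10 equiv), toluene, 50 °C; aqueous work-up
Reagents that add atoms: none
Why: Acid-catalysed transacetalisation moves both methoxymethyl groups onto benzyl alcohol, any exchange at the benzyl acetal is degenerate in this medium, and the 2,6-disubstituted acid is too hindered to esterify.

Step 17
Reactants: 25 racemic diol acid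
Product: 26 racemic 1-(benzyloxy)-4-hydroxy-10-methoxy-5,8-dimethyl-3,7-dioxo-1,3-dihydro-7H-isobenzofuro[4,5-b][1,4]benzodioxepine-11-carbaldehyde (O-benzyl pseudo-ester of stictic acid)
Conditions: DCC (1.5 equiv), DMAP (0.1 equiv), CH2Cl2, 2 mM, rt
Reagents that add atoms: none
Why: Steglich-type carbodiimide lactonisation closes the seven-membered depsidone ring because only the C5 phenol next to the ether bridge can reach the activated acid, while the chelated C7 phenol cannot.

Step 18
Reactants: 26 racemic depsidone aldehyde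
Product: 27 (1R)-1-(benzyloxy)-4-hydroxy-10-methoxy-5,8-dimethyl-3,7-dioxo-1,3-dihydro-7H-isobenzofuro[4,5-b][1,4]benzodioxepine-11-carbaldehyde
Conditions: preparative chiral SFC, amylose tris(3,5-dimethylphenylcarbamate) phase, CO2/iPrOH; configuration assigned by X-ray anomalous dispersion
Reagents that add atoms: none
Why: Chromatographic resolution on a chiral stationary phase fixes the absolute configuration here because the O-benzyl acetal carbon, unlike a free lactol, cannot epimerise under neutral conditions; the unwanted antipode can be racemised with acid and benzyl alcohol and recycled.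

Step 19
Reactants: 27 (R)-depsidone aldehyde
Product: 28 (1R)-1-(benzyloxy)-4-hydroxy-11-(hydroxymethyl)-10-methoxy-5,8-dimethyl-1H,7H-isobenzofuro[4,5-b][1,4]benzodioxepine-3,7-dione
Conditions: NaBH4 (1.5 equiv), THF/MeOH (9:1), −20 °C, 20 min; AcOH quench
Reagents that add atoms: none
Why: Borohydride carbonyl reduction of the aromatic aldehyde is far faster than attack on the hindered depsidone ester or the lactone, and no bond to the acetal stereocentre is touched.

Step 20
Reactants: 28 (R)-benzyl acetal alcohol
Product: 29 (1R)-1,4-dihydroxy-11-(hydroxymethyl)-10-methoxy-5,8-dimethyl-1H,7H-isobenzofuro[4,5-b][1,4]benzodioxepine-3,7-dione (target, CNP0367167.1)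
Conditions: H2 (1 atm), Pd/C (10 wt% Pd), EtOAc, rt, stopped after 1 equiv uptake; filtration and evaporation below 20 °C
Reagents that add atoms: none
Why: Catalytic hydrogenolysis cleaves the O–CH2Ph bond and not a bond to the acetal carbon, so the lactol is released with retention as the (R)-enantiomer under neutral aprotic conditions where ring-chain tautomerism is slow.

**Compound list**
1 | trimethyl phosphonoacetate | COC(=O)CP(=O)(OC)OC | starting material
2 | 2,2-dimethoxyacetaldehyde (60 wt% aqueous solution) | COC(OC)C=O | starting material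
3 | methyl (E)-4,4-dimethoxybut-2-enoate | COC(=O)/C=C/C(OC)OC | intermediate
4 | methyl 3-oxopentanoate | CCC(=O)CC(=O)OC | starting material
5 | Michael adduct, dimethyl 3-(dimethoxymethyl)-2-propanoylpentanedioate (not isolated, diastereomer mixture) | CCC(=O)C(C(=O)OC)C(CC(=O)OC)C(OC)OC | intermediate
6 | methyl 6-(dimethoxymethyl)-3-methyl-2,4-dioxocyclohexane-1-carboxylate (diastereomer and enol mixture) | COC(=O)C1C(C(OC)OC)CC(=O)C(C)C1=O | intermediate
7 | methyl 6-(dimethoxymethyl)-2,4-dihydroxy-3-methylbenzoate | COC(=O)c1c(O)c(C)c(O)cc1C(OC)OC | intermediate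
8 | aldehyde ester, methyl 6-formyl-2,4-dihydroxy-3-methylbenzoate (not isolated) | COC(=O)c1c(O)c(C)c(O)cc1C=O | intermediate
9 | racemic 3,5,7-trihydroxy-6-methyl-3H-isobenzofuran-1-one | O=C1OC(O)c2cc(O)c(C)c(O)c12 | intermediate
10 | racemic 3-(benzyloxy)-5,7-dihydroxy-6-methyl-3H-isobenzofuran-1-one | O=C1OC(OCc3ccccc3)c2cc(O)c(C)c(O)c12 | intermediate
11 | racemic 3-(benzyloxy)-5,7-bis(methoxymethoxy)-6-methyl-3H-isobenzofuran-1-one | O=C1OC(OCc3ccccc3)c2cc(OCOC)c(C)c(OCOC)c12 | intermediate
12 | racemic 3-(benzyloxy)-4-bromo-5,7-bis(methoxymethoxy)-6-methyl-3H-isobenzofuran-1-one | O=C1OC(OCc3ccccc3)c2c(Br)c(OCOC)c(C)c(OCOC)c12 | intermediate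
13 | pinacol boronate, racemic 3-(benzyloxy)-5,7-bis(methoxymethoxy)-6-methyl-4-(4,4,5,5-tetramethyl-1,3,2-dioxaborolan-2-yl)-3H-isobenzofuran-1-one (not isolated) | O=C1OC(OCc3ccccc3)c2c(B4OC(C)(C)C(C)(C)O4)c(OCOC)c(C)c(OCOC)c12 | intermediate
14 | racemic 3-(benzyloxy)-4-hydroxy-5,7-bis(methoxymethoxy)-6-methyl-3H-isobenzofuran-1-one | O=C1OC(OCc3ccccc3)c2c(O)c(OCOC)c(C)c(OCOC)c12 | intermediate
15 | 1-fluoro-3-methoxy-5-methylbenzene (3-fluoro-5-methylanisole) | COc1cc(C)cc(F)c1 | starting material
16 | 2-bromo-1-fluoro-5-methoxy-3-methylbenzene | COc1cc(C)c(Br)c(F)c1 | intermediate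
17 | aryllithium, (3-bromo-2-fluoro-6-methoxy-4-methylphenyl)lithium (not isolated) | COc1cc(C)c(Br)c(F)c1[Li] | intermediate
18 | 3-bromo-2-fluoro-6-methoxy-4-methylbenzaldehyde | COc1cc(C)c(Br)c(F)c1C=O | intermediate
19 | 2-(3-bromo-2-fluoro-6-methoxy-4-methylphenyl)-1,3-dioxolane | COc1cc(C)c(Br)c(F)c1C1OCCO1 | intermediate
20 | aryllithium, [3-(1,3-dioxolan-2-yl)-2-fluoro-4-methoxy-6-methylphenyl]lithium (not isolated) | COc1cc(C)c([Li])c(F)c1C1OCCO1 | intermediate
21 | allyl 3-(1,3-dioxolan-2-yl)-2-fluoro-4-methoxy-6-methylbenzoate | C=CCOC(=O)c1c(C)cc(OC)c(C2OCCO2)c1F | intermediate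
22 | allyl 2-fluoro-3-formyl-4-methoxy-6-methylbenzoate | C=CCOC(=O)c1c(C)cc(OC)c(C=O)c1F | intermediate
23 | racemic allyl 2-{[3-(benzyloxy)-5,7-bis(methoxymethoxy)-6-methyl-1-oxo-1,3-dihydroisobenzofuran-4-yl]oxy}-3-formyl-4-methoxy-6-methylbenzoate | C=CCOC(=O)c1c(C)cc(OC)c(C=O)c1Oc1c(OCOC)c(C)c(OCOC)c2C(=O)OC(OCc3ccccc3)c12 | intermediate
24 | racemic 2-{[3-(benzyloxy)-5,7-bis(methoxymethoxy)-6-methyl-1-oxo-1,3-dihydroisobenzofuran-4-yl]oxy}-3-formyl-4-methoxy-6-methylbenzoic acid | OC(=O)c1c(C)cc(OC)c(C=O)c1Oc1c(OCOC)c(C)c(OCOC)c2C(=O)OC(OCc3ccccc3)c12 | intermediate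
25 | racemic 2-{[3-(benzyloxy)-5,7-dihydroxy-6-methyl-1-oxo-1,3-dihydroisobenzofuran-4-yl]oxy}-3-formyl-4-methoxy-6-methylbenzoic acid | OC(=O)c1c(C)cc(OC)c(C=O)c1Oc1c(O)c(C)c(O)c2C(=O)OC(OCc3ccccc3)c12 | intermediate
26 | racemic 1-(benzyloxy)-4-hydroxy-10-methoxy-5,8-dimethyl-3,7-dioxo-1,3-dihydro-7H-isobenzofuro[4,5-b][1,4]benzodioxepine-11-carbaldehyde | COc1cc(C)c2c(c1C=O)Oc1c(c(C)c(O)c3c1C(OCc4ccccc4)OC3=O)OC2=O | intermediate
27 | (1R)-1-(benzyloxy)-4-hydroxy-10-methoxy-5,8-dimethyl-3,7-dioxo-1,3-dihydro-7H-isobenzofuro[4,5-b][1,4]benzodioxepine-11-carbaldehyde | COc1cc(C)c2c(c1C=O)Oc1c(c(C)c(O)c3c1[C@H](OCc4ccccc4)OC3=O)OC2=O | intermediate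
28 | (1R)-1-(benzyloxy)-4-hydroxy-11-(hydroxymethyl)-10-methoxy-5,8-dimethyl-1H,7H-isobenzofuro[4,5-b][1,4]benzodioxepine-3,7-dione | COc1cc(C)c2c(c1CO)Oc1c(c(C)c(O)c3c1[C@H](OCc4ccccc4)OC3=O)OC2=O | intermediate
29 | (1R)-1,4-dihydroxy-11-(hydroxymethyl)-10-methoxy-5,8-dimethyl-1H,7H-isobenzofuro[4,5-b][1,4]benzodioxepine-3,7-dione, (R)-cryptostictic acid | COc1cc(C)c2c(c1CO)Oc1c(c(C)c(O)c3c1[C@H](O)OC3=O)OC2=O | target

**Summary**
Total step count: 20.
Longest linear sequence: 15 steps (steps 1 to 8, then 14 to 20); the ring A branch is steps 9 to 13.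

**Steps most likely to fail**

Step 3 (aromatisation of the acetal-bearing dione). The quinone dehydrogenation may stall, or acid traces may cleave the acetal before the ring is aromatic. Fallback: setting out from dione 6, aromatise and ring-brominate in one operation with Br2 (2.1 equiv) and NaOAc in AcOH at rt (α-bromination, loss of HBr, then electrophilic bromination of the resorcylate at its only free position). Aqueous work-up gives methyl 5-bromo-6-formyl-2,4-dihydroxy-3-methylbenzoate F1. Aqueous NaOH then acid closes it to racemic 4-bromo-3,5,7-trihydroxy-6-methyl-3H-isobenzofuran-1-one F2. Benzyl alcohol with camphorsulfonic acid gives racemic 3-(benzyloxy)-4-bromo-5,7-dihydroxy-6-methyl-3H-isobenzofuran-1-one F3. NaH and MOMCl then bring it back to the route at bromide 12, bypassing 7 to 11.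

Step 14 (SNAr to a tetra-ortho-substituted diaryl ether). Steric crowding on both partners may make the substitution slow. Fallback: reverse the polarity, setting out from fluoride 22 and bromide 12. Fluoride 22 is converted with the sodium alkoxide of 2-(methylsulfonyl)ethanol (NaH, DMF, 0 °C; addition–elimination, then loss of methyl vinyl sulfone) into the phenol allyl 3-formyl-2-hydroxy-4-methoxy-6-methylbenzoate F4. F4 is coupled with aryl bromide 12 in a ligand-accelerated Ullmann ether synthesis (CuI, N,N-dimethylglycine, Cs2CO3, 1,4-dioxane, 100 °C), coming back to the route at diaryl ether 23.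

Step 20 (final hydrogenolysis). Hydrogenolysis may also attack the electron-rich benzylic alcohol of ring A or over-reduce the lactol. Fallback: leave the resolution to the end, setting out from racemic aldehyde 26. NaBH4 as in step 19 gives the racemic alcohol 1-(benzyloxy)-4-hydroxy-11-(hydroxymethyl)-10-methoxy-5,8-dimethyl-1H,7H-isobenzofuro[4,5-b][1,4]benzodioxepine-3,7-dione F5. The benzyl acetal is hydrolysed with 0.5 M H2SO4 in 1,4-dioxane/water at 50 °C to racemic cryptostictic acid F6. The (R)-enantiomer is then isolated by preparative chiral SFC on a sub-ambient column with cold, alcohol-free work-up, coming back to the route at 29.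

**Further compounds**
F1 | step 3 | methyl 5-bromo-6-formyl-2,4-dihydroxy-3-methylbenzoate | COC(=O)c1c(O)c(C)c(O)c(Br)c1C=O
F2 | step 3 | racemic 4-bromo-3,5,7-trihydroxy-6-methyl-3H-isobenzofuran-1-one | O=C1OC(O)c2c(Br)c(O)c(C)c(O)c12
F3 | step 3 | racemic 3-(benzyloxy)-4-bromo-5,7-dihydroxy-6-methyl-3H-isobenzofuran-1-one | O=C1OC(OCc3ccccc3)c2c(Br)c(O)c(C)c(O)c12
F4 | step 14 | allyl 3-formyl-2-hydroxy-4-methoxy-6-methylbenzoate | C=CCOC(=O)c1c(C)cc(OC)c(C=O)c1O
F5 | step 20 | racemic 1-(benzyloxy)-4-hydroxy-11-(hydroxymethyl)-10-methoxy-5,8-dimethyl-1H,7H-isobenzofuro[4,5-b][1,4]benzodioxepine-3,7-dione | COc1cc(C)c2c(c1CO)Oc1c(c(C)c(O)c3c1C(OCc4ccccc4)OC3=O)OC2=O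
F6 | step 20 | racemic cryptostictic acid | COc1cc(C)c2c(c1CO)Oc1c(c(C)c(O)c3c1C(O)OC3=O)OC2=O
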